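Retrosynthesis: the aryl C6–CH2 bond is cut first (sp2–sp3 Negishi coupling), giving 6-iodokaempferol as its MOM ether and (R)-α-cyclogeranyl iodide. The cyclohexene is then cut in one stroke at C1'–C2' and C3'–C4' (C1' = stereocentre, C2' = methyl-bearing sp2 carbon, C6' = CMe2).
Enabling feature: the five-carbon chain CH2(exocyclic)–C1'–C6'–C5'–C4' is symmetric about the quaternary C6', so it maps onto achiral 3,3-dimethylpentanedial; C2'(CH3)=C3' maps onto (E)-1-nitropropene.
Forward: an amine-catalysed Michael/Henry domino desymmetrises the dialdehyde and closes the six-membered ring. The helpers (NO2, C4'-OH, CHO) are then removed: nitroalkene → ketone → enol triflate → C2'=C3' alkene, and CHO → CH2OH → CH2I.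
The flavonol comes from kaempferol (MOM ethers, iodination at C6 directed by the free 5-OH); coupling and MOM removal finish the synthesis.
Stereochemistry: the only stereocentre (C1', R) is set in the domino step by the (S)-configured prolinol silyl ether catalyst; after the in-flask reduction it is never again alpha to a carbonyl group.

Key step: step 3

Assumption: the sense of induction of the (S)-catalyst is taken from the usual face-shielding model for aldehyde/nitroalkene additions (the (R)-catalyst would be used if it proves opposite); the nitro-, hydroxyl- and methyl-bearing ring centres of the intermediates are written for the expected main diastereomer and are erased later.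

Step 1
Reactants: 1 3,3-dimethylpentane-1,5-diol
Product: 2 3,3-dimethylpentanedial
Conditions: (COCl)2, DMSO, CH2Cl2, −78 °C; Et3N, −78 → 0 °C
Reagents that add atoms: none
Why: Swern oxidation; activated DMSO should oxidise both primary alcohols to aldehydes without over-oxidation, and no stereocentre is involved.

Step 2
Reactants: 3 1-nitropropan-2-ol (racemic)
Product: 4 (E)-1-nitroprop-1-ene
Conditions: phthalic anhydride, 150 → 180 °C, product distilled off at reduced pressure
Reagents that add atoms: none
Why: Dehydration of a β-nitro alcohol (acylation, then elimination across the acidic α-nitro C–H); the conjugated (E)-nitroalkene is the thermodynamic product and is used fresh.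

Step 3
Reactants: 2 3,3-dimethylpentanedial (excess); 4 (E)-1-nitroprop-1-ene
Product: 7 (1S,2S,3R,4S)-4-(hydroxymethyl)-3,5,5-trimethyl-2-nitrocyclohexan-1-ol, via Michael adduct 5 (not isolated), via hydroxy nitro aldehyde 6 (not isolated)
Conditions: (S)-α,α-diphenylprolinol trimethylsilyl ether (10 mol %), THF, 23 °C; then MeOH, NaBH4, 0 °C
Reagents that add atoms: none
Why: The secondary amine condenses with one of the two homotopic formylmethyl arms of 2 to an (E)-enamine, one face of which is shielded by the diphenyl(silyloxy)methyl group; this adds to the β-carbon of 4 through an acyclic synclinal transition state (C1'–C2' bond, Michael addition), and after hydrolysis the nitro-bearing carbon adds to the distal aldehyde (C3'–C4' bond, intramolecular Henry reaction). The closest known reaction type is the diarylprolinol silyl ether-catalysed domino Michael/Henry reaction of pentane-1,5-dial with nitroalkenes, here run on the 3,3-dimethyl homologue. The ring closes in the 6-exo-trig mode (nitronate carbon onto the exocyclic C=O); the four-membered alternative at the proximal aldehyde is out of reach and the gem-dimethyl group favours the folded chain. The stereocentre that survives (formyl-bearing carbon, later C1') is fixed by the catalyst through the choice of enamine face, the methyl-bearing carbon by the syn topicity of the addition, and the nitro- and hydroxyl-bearing carbons by equilibration of the reversible Henry step to equatorial NO2 and OH; the last three are erased later. The step needs mono-addition and retention of the α-formyl configuration: excess 2 should secure the first, and the second is secured by the quaternary neighbour, which slows re-enolisation, and by reducing the aldehyde with NaBH4 in the same flask.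

Step 4
Reactants: 7 (1S,2S,3R,4S)-4-(hydroxymethyl)-3,5,5-trimethyl-2-nitrocyclohexan-1-ol
Product: 9 [(1S,2R)-2,6,6-trimethyl-3-nitrocyclohex-3-en-1-yl]methyl acetate, via diacetate 8 (not isolated)
Conditions: Ac2O, pyridine, DMAP (cat.), CH2Cl2, 0 → 23 °C; then Et3N, 23 °C
Reagents that add atoms: acetic anhydride, CC(=O)OC(C)=O
Why: Both hydroxyls are acetylated; the β-acetoxy nitro unit should then eliminate acetic acid (E1cB across the acidic α-nitro C–H) to the conjugated nitroalkene, while the primary acetate stays as protecting group and C1 carries no acidic hydrogen.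

Step 5
Reactants: 9 [(1S,2R)-2,6,6-trimethyl-3-nitrocyclohex-3-en-1-yl]methyl acetate
Product: 10 [(1S,2R)-2,6,6-trimethyl-3-oxocyclohexyl]methyl acetate
Conditions: Raney nickel (Ni), NaH2PO2·H2O, EtOH, aqueous AcOH/pyridine buffer (pH 5), 40 °C
Reagents that add atoms: water, O
Why: Reductive Nef-type conversion of a conjugated nitroalkene: reduction to the oxime/imine stage and hydrolysis in the buffer should give the ketone at the former nitro carbon; the acetate survives at pH 5 and C1 (beta to the new carbonyl) cannot epimerise.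

Step 6
Reactants: 10 [(1S,2R)-2,6,6-trimethyl-3-oxocyclohexyl]methyl acetate
Product: 11 [(1R)-2,6,6-trimethyl-3-(trifluoromethanesulfonyloxy)cyclohex-2-en-1-yl]methyl acetate
Conditions: Tf2O, 2,6-di-tert-butyl-4-methylpyridine, CH2Cl2, 0 → 23 °C
Reagents that add atoms: trifluoromethanesulfonic anhydride, O=S(=O)(OS(=O)(=O)C(F)(F)F)C(F)(F)F
Why: Enol triflate formation by O-triflation of the ketone and proton loss from the oxocarbenium ion, which under these non-enolate conditions should favour the more substituted enol triflate (methyl-bearing carbon); this places the double bond between C2' and C3' and removes the epimerisable methyl centre.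

Step 7
Reactants: 11 [(1R)-2,6,6-trimethyl-3-(trifluoromethanesulfonyloxy)cyclohex-2-en-1-yl]methyl acetate
Product: 13 [(1R)-2,6,6-trimethylcyclohex-2-en-1-yl]methanol, via alkenyl acetate 12 (not isolated)
Conditions: Pd(OAc)2 (5 mol %), PPh3, Et3N, HCO2H, DMF, 60 °C; then K2CO3, MeOH, 23 °C
Reagents that add atoms: none
Why: Palladium-catalysed formate reduction of an enol triflate (oxidative addition to zerovalent palladium, decarboxylation of formate to a palladium hydride, reductive elimination) should replace OTf by H without moving the double bond; K2CO3/MeOH then transesterifies the acetate.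

Step 8
Reactants: 13 [(1R)-2,6,6-trimethylcyclohex-2-en-1-yl]methanol
Product: 14 (6R)-6-(iodomethyl)-1,5,5-trimethylcyclohex-1-ene
Conditions: I2, PPh3, imidazole, CH2Cl2, 0 → 23 °C
Reagents that add atoms: iodine, II
Why: Appel-type iodination; SN2 displacement of the oxyphosphonium group at the primary carbon leaves the neighbouring stereocentre and the alkene untouched.

Step 9
Reactants: 15 kaempferol
Product: 16 5-hydroxy-3,7-bis(methoxymethoxy)-2-[4-(methoxymethoxy)phenyl]-4H-chromen-4-one
Conditions: MOMCl (3.3 equiv), i-Pr2NEt, CH2Cl2, 0 → 23 °C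
Reagents that add atoms: chloromethyl methyl ether, COCCl
Why: Williamson-type O-alkylation; the 5-hydroxyl is hydrogen-bonded to the C4 carbonyl and should stay free while the 3-, 7- and 4'-hydroxyls are etherified.

Step 10
Reactants: 16 5-hydroxy-3,7-bis(methoxymethoxy)-2-[4-(methoxymethoxy)phenyl]-4H-chromen-4-one
Product: 17 5-hydroxy-6-iodo-3,7-bis(methoxymethoxy)-2-[4-(methoxymethoxy)phenyl]-4H-chromen-4-one
Conditions: BnMe3N+ ICl2− (1.05 equiv), CaCO3, CH2Cl2–MeOH, 23 °C
Reagents that add atoms: benzyltrimethylammonium dichloroiodate, C[N+](C)(C)Cc1ccccc1.Cl[I-]Cl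
Why: Electrophilic aromatic iodination of ring A; with the 5-hydroxyl free and chelated, substitution should go ortho to it at C6 rather than at C8.

Step 11
Reactants: 17 5-hydroxy-6-iodo-3,7-bis(methoxymethoxy)-2-[4-(methoxymethoxy)phenyl]-4H-chromen-4-one
Product: 18 6-iodo-3,5,7-tris(methoxymethoxy)-2-[4-(methoxymethoxy)phenyl]-4H-chromen-4-one
Conditions: NaH, MOMCl, DMF, 0 °C
Reagents that add atoms: chloromethyl methyl ether, COCCl
Why: Williamson etherification; NaH breaks the hydrogen bond of the 5-hydroxyl so that the last acidic proton is masked before the organozinc step.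

Step 12
Reactants: 14 (6R)-6-(iodomethyl)-1,5,5-trimethylcyclohex-1-ene; 18 6-iodo-3,5,7-tris(methoxymethoxy)-2-[4-(methoxymethoxy)phenyl]-4H-chromen-4-one
Product: 20 3,5,7-tris(methoxymethoxy)-2-[4-(methoxymethoxy)phenyl]-6-{[(1R)-2,6,6-trimethylcyclohex-2-en-1-yl]methyl}-4H-chromen-4-one, via alkylzinc iodide 19 (not isolated)
Conditions: Zn dust, LiCl, THF, 40 °C; then 18, Pd(OAc)2 (5 mol %), SPhos (10 mol %), THF–NMP, 50 °C
Reagents that add atoms: zinc, [Zn] (stays in 19 only)
Why: Zinc insertion into the primary C–I bond followed by Negishi coupling (oxidative addition of the aryl iodide to zerovalent palladium, transmetalation, reductive elimination); the bulky biaryl phosphine should favour reductive elimination over β-hydride elimination, and the stereocentre, beta to the metal, is not involved.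

Step 13
Reactants: 20 3,5,7-tris(methoxymethoxy)-2-[4-(methoxymethoxy)phenyl]-6-{[(1R)-2,6,6-trimethylcyclohex-2-en-1-yl]methyl}-4H-chromen-4-one
Product: 21 ugonin G
Conditions: ZnBr2, n-PrSH, CH2Cl2, 0 → 23 °C
Reagents that add atoms: none
Why: Lewis acid-mediated cleavage of the four MOM acetals with capture of the methoxymethyl cation by the thiol; the conditions are mild enough that the trisubstituted alkene should not be protonated, which would let a neighbouring phenol close a chroman ring onto C2'.

Compound list
1 | 3,3-dimethylpentane-1,5-diol | OCCC(C)(C)CCO | starting material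
2 | 3,3-dimethylpentanedial | O=CCC(C)(C)CC=O | intermediate
3 | 1-nitropropan-2-ol (racemic) | CC(O)C[N+](=O)[O-] | starting material
4 | (E)-1-nitroprop-1-ene | C/C=C/[N+](=O)[O-] | intermediate
5 | (2S)-3,3-dimethyl-2-[(2R)-1-nitropropan-2-yl]pentanedial | O=C[C@@H]([C@@H](C)C[N+](=O)[O-])C(C)(C)CC=O | intermediate (not isolated)
6 | (1S,4S,5S,6R)-4-hydroxy-2,2,6-trimethyl-5-nitrocyclohexane-1-carbaldehyde | O=C[C@H]1[C@@H](C)[C@H]([N+](=O)[O-])[C@@H](O)CC1(C)C | intermediate (not isolated)
7 | (1S,2S,3R,4S)-4-(hydroxymethyl)-3,5,5-trimethyl-2-nitrocyclohexan-1-ol | OC[C@H]1[C@@H](C)[C@H]([N+](=O)[O-])[C@@H](O)CC1(C)C | intermediate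
8 | [(1S,2R,3S,4S)-4-acetoxy-2,6,6-trimethyl-3-nitrocyclohexyl]methyl acetate | CC(=O)OC[C@H]1[C@@H](C)[C@H]([N+](=O)[O-])[C@@H](OC(C)=O)CC1(C)C | intermediate (not isolated)
9 | [(1S,2R)-2,6,6-trimethyl-3-nitrocyclohex-3-en-1-yl]methyl acetate | CC(=O)OC[C@H]1[C@@H](C)C([N+](=O)[O-])=CCC1(C)C | intermediate
10 | [(1S,2R)-2,6,6-trimethyl-3-oxocyclohexyl]methyl acetate | CC(=O)OC[C@H]1[C@@H](C)C(=O)CCC1(C)C | intermediate
11 | [(1R)-2,6,6-trimethyl-3-(trifluoromethanesulfonyloxy)cyclohex-2-en-1-yl]methyl acetate | CC(=O)OC[C@H]1C(C)=C(OS(=O)(=O)C(F)(F)F)CCC1(C)C | intermediate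
12 | [(1R)-2,6,6-trimethylcyclohex-2-en-1-yl]methyl acetate | CC(=O)OC[C@H]1C(C)=CCCC1(C)C | intermediate (not isolated)
13 | [(1R)-2,6,6-trimethylcyclohex-2-en-1-yl]methanol | OC[C@H]1C(C)=CCCC1(C)C | intermediate
14 | (6R)-6-(iodomethyl)-1,5,5-trimethylcyclohex-1-ene | IC[C@H]1C(C)=CCCC1(C)C | intermediate
15 | kaempferol, 3,5,7-trihydroxy-2-(4-hydroxyphenyl)-4H-chromen-4-one | O=c1c(O)c(-c2ccc(O)cc2)oc2cc(O)cc(O)c12 | starting material
16 | 5-hydroxy-3,7-bis(methoxymethoxy)-2-[4-(methoxymethoxy)phenyl]-4H-chromen-4-one | COCOc1ccc(cc1)-c1oc2cc(OCOC)cc(O)c2c(=O)c1OCOC | intermediate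
17 | 5-hydroxy-6-iodo-3,7-bis(methoxymethoxy)-2-[4-(methoxymethoxy)phenyl]-4H-chromen-4-one | COCOc1ccc(cc1)-c1oc2cc(OCOC)c(I)c(O)c2c(=O)c1OCOC | intermediate
18 | 6-iodo-3,5,7-tris(methoxymethoxy)-2-[4-(methoxymethoxy)phenyl]-4H-chromen-4-one | COCOc1ccc(cc1)-c1oc2cc(OCOC)c(I)c(OCOC)c2c(=O)c1OCOC | intermediate
19 | {[(1R)-2,6,6-trimethylcyclohex-2-en-1-yl]methyl}zinc iodide | I[Zn]C[C@H]1C(C)=CCCC1(C)C | intermediate (not isolated)
20 | 3,5,7-tris(methoxymethoxy)-2-[4-(methoxymethoxy)phenyl]-6-{[(1R)-2,6,6-trimethylcyclohex-2-en-1-yl]methyl}-4H-chromen-4-one | COCOc1ccc(cc1)-c1oc2cc(OCOC)c(C[C@H]3C(C)=CCCC3(C)C)c(OCOC)c2c(=O)c1OCOC | intermediate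
21 | ugonin G, 3,5,7-trihydroxy-2-(4-hydroxyphenyl)-6-{[(1R)-2,6,6-trimethylcyclohex-2-en-1-yl]methyl}-4H-chromen-4-one | CC1=CCCC(C)(C)[C@H]1Cc1c(O)cc2oc(-c3ccc(O)cc3)c(O)c(=O)c2c1O | target

Total step count: 13. Longest linear sequence: 9 steps (steps 1, 3, 4, 5, 6, 7, 8, 12, 13).

Steps most likely to fail

Step 3. With the bulky catalyst, enamine formation and conjugate addition at the formylmethyl arm next to the quaternary carbon may be too slow, so that 4 oligomerises and the α-formyl centre equilibrates before reduction. The fallback sets out from 2 and comes back at 7; it uses the chiral amine as a smaller, stoichiometric auxiliary. Compound 2 would be condensed with (S)-2-(methoxymethyl)pyrrolidine (2.2 equiv, K2CO3, Et2O) to the bis-enamine (2S,2'S)-1,1'-[(1E,4E)-3,3-dimethylpenta-1,4-diene-1,5-diyl]bis[2-(methoxymethyl)pyrrolidine] F1. One equivalent of 4 at −78 °C should add to one enamine arm (stoichiometric enamine/nitroalkene Michael addition, with the same face shielded as in step 3). Buffered aqueous hydrolysis (pH 5) should release 5, which closes to 6 (catalytic Et3N) and is reduced with NaBH4 to 7.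

Step 6. Proton loss from the methylene side of the O-triflylated ketone would give the less substituted enol triflate and put the double bond between C3' and C4'. The fallback sets out from 9 and comes back at 12; it makes the alkene without any enolisation. Et3N should isomerise 9 to the allylic nitro compound [(1S,2R)-2,6,6-trimethyl-3-nitrocyclohex-4-en-1-yl]methyl acetate F2 (both C3 epimers). Pd(PPh3)4 should ionise its C–NO2 bond, and the allylpalladium intermediate can lose a β-hydrogen only from C2, because the other allyl terminus adjoins the quaternary carbon. This gives the diene [(1S)-2,6,6-trimethylcyclohexa-2,4-dien-1-yl]methyl acetate F3. Diimide (2-nitrobenzenesulfonylhydrazide, Et3N, 23 °C) should then reduce the disubstituted C4=C5 bond in preference to the trisubstituted one and give 12.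

Step 12. Transmetalation and reductive elimination at the doubly ortho-substituted arylpalladium intermediate may be slow, leaving β-hydride elimination of the alkyl group and protonation of 19 as the main paths. The fallback sets out from 13 and 18 and comes back at 20; it reverses the polarity and makes the bond by carbonyl addition. Alcohol 13 would be oxidised (the triacetoxy periodinane DMP, NaHCO3, CH2Cl2) to (1R)-2,6,6-trimethylcyclohex-2-ene-1-carbaldehyde F4, used at once because its stereocentre is enolisable. Iodide 18 would be converted with i-PrMgCl·LiCl at −40 °C into {3,5,7-tris(methoxymethoxy)-2-[4-(methoxymethoxy)phenyl]-4-oxo-4H-chromen-6-yl}magnesium chloride F5, which should add to F4 to give the carbinol 6-{hydroxy[(1R)-2,6,6-trimethylcyclohex-2-en-1-yl]methyl}-3,5,7-tris(methoxymethoxy)-2-[4-(methoxymethoxy)phenyl]-4H-chromen-4-one F6 (both carbinol epimers). Its xanthate, O-{[3,5,7-tris(methoxymethoxy)-2-[4-(methoxymethoxy)phenyl]-4-oxo-4H-chromen-6-yl][(1R)-2,6,6-trimethylcyclohex-2-en-1-yl]methyl} S-methyl carbonodithioate F7 (NaH, CS2, MeI), would be reduced with Bu3SnH/AIBN (Barton–McCombie deoxygenation) to 20.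

Further compounds
F1 | step 3 | (2S,2'S)-1,1'-[(1E,4E)-3,3-dimethylpenta-1,4-diene-1,5-diyl]bis[2-(methoxymethyl)pyrrolidine] | COC[C@@H]1CCCN1/C=C/C(C)(C)/C=C/N1CCC[C@H]1COC
F2 | step 6 | [(1S,2R)-2,6,6-trimethyl-3-nitrocyclohex-4-en-1-yl]methyl acetate (both C3 epimers) | CC(=O)OC[C@H]1[C@@H](C)C([N+](=O)[O-])C=CC1(C)C
F3 | step 6 | [(1S)-2,6,6-trimethylcyclohexa-2,4-dien-1-yl]methyl acetate | CC(=O)OC[C@H]1C(C)=CC=CC1(C)C
F4 | step 12 | (1R)-2,6,6-trimethylcyclohex-2-ene-1-carbaldehyde | O=C[C@H]1C(C)=CCCC1(C)C
F5 | step 12 | {3,5,7-tris(methoxymethoxy)-2-[4-(methoxymethoxy)phenyl]-4-oxo-4H-chromen-6-yl}magnesium chloride | COCOc1ccc(cc1)-c1oc2cc(OCOC)c([Mg]Cl)c(OCOC)c2c(=O)c1OCOC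
F6 | step 12 | 6-{hydroxy[(1R)-2,6,6-trimethylcyclohex-2-en-1-yl]methyl}-3,5,7-tris(methoxymethoxy)-2-[4-(methoxymethoxy)phenyl]-4H-chromen-4-one (both carbinol epimers) | COCOc1ccc(cc1)-c1oc2cc(OCOC)c(C(O)[C@H]3C(C)=CCCC3(C)C)c(OCOC)c2c(=O)c1OCOC
F7 | step 12 | O-{[3,5,7-tris(methoxymethoxy)-2-[4-(methoxymethoxy)phenyl]-4-oxo-4H-chromen-6-yl][(1R)-2,6,6-trimethylcyclohex-2-en-1-yl]methyl} S-methyl carbonodithioate | COCOc1ccc(cc1)-c1oc2cc(OCOC)c(C(OC(=S)SC)[C@H]3C(C)=CCCC3(C)C)c(OCOC)c2c(=O)c1OCOC
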